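**Plan**

- Retrosynthesis: the E-disubstituted CH=CH bond is cut first (cross-metathesis) into ring carbinol 19 and butenolide diene 31. Carbinol 19 is traced back through allylic transposition, epoxidation, carboalumination and propargylation to ester 8. The cyclohexene of 8 is then cut in one stroke at its C(CH3)2–C(=C) bond and at its CH2–CH2 bond.
- Enabling feature: in the trimethylcyclohexene ring the C(CH3)2–CH2 edge is an isobutene unit. The other four ring carbons (the carbon bearing the side chain, C–CH3, CH2, CH2), with the first side-chain carbon as an ester, are C3–C6 and the 3-carboxylate of a 4-methyl-2-pyranone whose O–C(=O) bridge leaves as CO2.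
- Forward order: the carbocycle is made first (step 2), trimmed to the bromide and extended to (S)-carbinol 19 (steps 3–9). The lactone ring is closed separately by Dieckmann condensation on a glycidate-derived chain (steps 10–15). Union (step 16) and desilylation (step 17) follow.
- Stereochemistry: the tertiary carbinol comes from Ti/L-(+)-tartrate epoxidation followed by a transposition that leaves its C–O bond intact. The lactone stereocentre comes from methyl (S)-glycidate. The trisubstituted alkene comes from anti-carbomagnesiation and iodinolysis with retention, and the disubstituted alkene from E-selective metathesis.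

Key step: step 2

Assumption: 1, 2, 5, 11, 20, 21 and 25 are taken as purchasable; compounds 3–16 carry no stereocentre that reaches the target (6 is racemic).

**Route**

Step 1
Reactants: 1 diethyl 2-(propan-2-ylidene)propanedioate; 2 N,N-dimethylformamide dimethyl acetal
Product: 4 ethyl 4-methyl-2-oxo-2H-pyran-3-carboxylate, via dienamine diester 3 (not isolated)
Conditions: 2 (1.1 equiv), neat, 110 °C, −MeOH; then AcOH/H2O (4:1), 90 °C
Reagents that add atoms: water, O
Why: Condensation of the amide acetal at a γ-methyl group of the alkylidene malonate (vinylogous enamine formation) gives a push–pull dienamine, and aqueous acid should hydrolyse the enamine and lactonise the resulting enol onto the cis ester to close the 2-pyranone.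

Step 2
Reactants: 4 ethyl 4-methyl-2-oxo-2H-pyran-3-carboxylate; 5 2-methylprop-1-ene (isobutene)
Product: 7 ethyl 2,6,6-trimethylcyclohexa-1,3-diene-1-carboxylate, via bicyclic lactone 6 (not isolated)
Conditions: 5 (15 equiv), toluene, BHT (1 mol%), sealed autoclave, 170 °C
Reagents that add atoms: none
Why: The 2-pyranone 4 is an electron-poor cyclic diene (C3 and C6 are the diene ends, the lactone and the C3 ester lower the LUMO) and isobutene is a nucleophilic 1,1-dialkyl alkene, so an inverse-electron-demand Diels–Alder reaction should occur in which the alkene CH2 bonds to C6 and the developing tertiary cationic carbon is captured by the doubly acyl-stabilised C3, giving 2-oxabicyclo[2.2.2]octenone 6, which at this temperature loses CO2 by retro-[4+2] to the cyclohexa-1,3-diene 7. The closest known reaction type is the thermal cycloaddition/decarboxylation of 2-pyranone 3- and 5-carboxylates with ketene acetals, enol ethers and unactivated alkenes. The six-membered carbocycle is closed by an intermolecular suprafacial [4+2] addition across C3/C6 of the heterocycle and is then released from the bicycle by cycloreversion of the O–C(=O) bridge, which places the tetrasubstituted C=C between the ester-bearing and methyl-bearing carbons without any later alkene isomerisation. No stereocentre is carried forward, because both bridgeheads of 6 become sp2 in 7. The step needs regioselectivity (C(CH3)2 next to the ester carbon, CH2 next to the ring CH), and this is secured by the polarity match between the nucleophilic CH2 of the alkene and the electrophilic C6 of the pyranone, the same sense in which ketene acetals add. A second cycloaddition is not expected because 7 is a hindered diene with no extrudable bridge, and aromatisation is blocked by the quaternary carbon.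

Step 3
Reactants: 7 ethyl 2,6,6-trimethylcyclohexa-1,3-diene-1-carboxylate
Product: 8 ethyl 2,6,6-trimethylcyclohex-1-ene-1-carboxylate
Conditions: H2 (1 atm), RhCl(PPh3)3 (5 mol%), benzene/EtOH, rt
Reagents that add atoms: none
Why: Homogeneous hydrogenation with RhCl(PPh3)3 is sensitive to alkene substitution, so the cis-disubstituted ring alkene should be saturated while the tetrasubstituted, ester-bearing alkene stays in place; no stereocentre is formed.

Step 4
Reactants: 8 ethyl 2,6,6-trimethylcyclohex-1-ene-1-carboxylate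
Product: 9 (2,6,6-trimethylcyclohex-1-en-1-yl)methanol
Conditions: LiAlH4, Et2O, 0 °C → reflux; aqueous NaOH work-up
Reagents that add atoms: none
Why: Hydride reduction of the ester with LiAlH4 should give the primary allylic alcohol, the hindered tetrasubstituted alkene being inert to the reagent.

Step 5
Reactants: 9 (2,6,6-trimethylcyclohex-1-en-1-yl)methanol
Product: 10 2-(bromomethyl)-1,3,3-trimethylcyclohex-1-ene
Conditions: PBr3 (0.4 equiv), pyridine (cat.), pentane, −10 °C
Reagents that add atoms: phosphorus tribromide, BrP(Br)Br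
Why: Bromodehydroxylation with PBr3 (SN2 on the phosphite ester) at low temperature converts the primary allylic alcohol to the bromide without allylic transposition, which would have to create a quaternary centre.

Step 6
Reactants: 10 2-(bromomethyl)-1,3,3-trimethylcyclohex-1-ene; 11 1-(trimethylsilyl)propyne
Product: 14 2-(but-3-yn-1-yl)-1,3,3-trimethylcyclohex-1-ene, via lithiated silylpropyne 12 (not isolated), via silylated alkyne 13 (not isolated)
Conditions: 11, nBuLi, THF, −78 → −20 °C; 10, −78 °C → rt; then K2CO3 (cat.), MeOH, rt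
Reagents that add atoms: none
Why: The propargylic carbanion of 1-(trimethylsilyl)propyne alkylates the primary allylic bromide by SN2 at CH2 (the silyl group suppresses the allenyl mode, and attack at the ring carbon would build a quaternary centre beside C(CH3)2), and base-catalysed methanolysis then removes the C-silyl group.

Step 7
Reactants: 14 2-(but-3-yn-1-yl)-1,3,3-trimethylcyclohex-1-ene
Product: 16 (2E)-3-methyl-5-(2,6,6-trimethylcyclohex-1-en-1-yl)pent-2-en-1-ol, via alkenylalane 15 (not isolated)
Conditions: Me3Al (2 equiv), Cp2ZrCl2 (25 mol%), ClCH2CH2Cl, rt; then nBuLi, hexane/THF, 0 °C; (CH2O)n, rt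
Reagents that add atoms: trimethylaluminium, C[Al](C)C; paraformaldehyde (as formaldehyde), C=O
Why: Zirconium-catalysed syn-carboalumination of the terminal alkyne (Negishi carboalumination) places methyl on the inner and aluminium on the terminal carbon, and hydroxymethylation of the derived alanate with formaldehyde proceeds with retention, which fixes the E geometry.

Step 8
Reactants: 16 (2E)-3-methyl-5-(2,6,6-trimethylcyclohex-1-en-1-yl)pent-2-en-1-ol
Product: 17 [(2S,3S)-3-methyl-3-[2-(2,6,6-trimethylcyclohex-1-en-1-yl)ethyl]oxiran-2-yl]methanol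
Conditions: Ti(OiPr)4 (5 mol%), L-(+)-diethyl tartrate (7 mol%), tBuOOH, 4 Å sieves, CH2Cl2, −20 °C
Reagents that add atoms: tert-butyl hydroperoxide, CC(C)(C)OO
Why: Sharpless asymmetric epoxidation epoxidises only the allylic alcohol alkene, and with L-(+)-tartrate an (E)-3,3-disubstituted allylic alcohol of this type should give the (2S,3S)-epoxide, which sets the configuration of the future tertiary carbinol.

Step 9
Reactants: 17 [(2S,3S)-3-methyl-3-[2-(2,6,6-trimethylcyclohex-1-en-1-yl)ethyl]oxiran-2-yl]methanol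
Product: 19 (3S)-3-methyl-5-(2,6,6-trimethylcyclohex-1-en-1-yl)pent-1-en-3-ol, via epoxy iodide 18 (not isolated)
Conditions: PPh3, I2, imidazole, Et2O/MeCN, 0 °C; then Zn dust, EtOH, 40 °C
Reagents that add atoms: none
Why: Appel-type iodination of the primary alcohol followed by zinc insertion and β-elimination with epoxide opening (reductive ring opening of a 2,3-epoxy iodide) transposes the functionality to the tertiary allylic alcohol without breaking the C–O bond at the stereocentre, so the S configuration is retained.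

Step 10
Reactants: 20 prop-2-yn-1-ol; 21 allylmagnesium bromide (CH2=CHCH2MgBr)
Product: 23 (2Z)-3-iodo-2-(prop-2-en-1-yl)prop-2-en-1-ol, via alkenylmagnesium alkoxide 22 (not isolated)
Conditions: 21 (2.5 equiv), CuI (10 mol%), Et2O, −20 °C → rt; then I2, −78 → 0 °C
Reagents that add atoms: iodine, II
Why: Copper-assisted anti-carbomagnesiation of the propargylic alkoxide delivers allyl to the inner alkyne carbon and magnesium to the terminal carbon within a five-membered alkoxide chelate, and iodinolysis with retention gives the Z iodide in which iodine is cis to CH2OH.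

Step 11
Reactants: 23 (2Z)-3-iodo-2-(prop-2-en-1-yl)prop-2-en-1-ol
Product: 24 tert-butyl{[(2Z)-3-iodo-2-(prop-2-en-1-yl)prop-2-en-1-yl]oxy}dimethylsilane
Conditions: TBSCl, imidazole, CH2Cl2, rt
Reagents that add atoms: tert-butyldimethylsilyl chloride, CC(C)(C)[Si](C)(C)Cl
Why: Standard silylation of the primary alcohol (silyl ether formation) protects it against the organometallic and acylating steps that follow.

Step 12
Reactants: 24 tert-butyl{[(2Z)-3-iodo-2-(prop-2-en-1-yl)prop-2-en-1-yl]oxy}dimethylsilane; 25 methyl (2S)-oxirane-2-carboxylate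
Product: 28 methyl (2S,4Z)-2-(acetyloxy)-5-({[tert-butyl(dimethyl)silyl]oxy}methyl)octa-4,7-dienoate, via alkenylmagnesium chloride 26 (not isolated), via magnesium alkoxide 27 (not isolated)
Conditions: iPrMgCl·LiCl, THF, 0 °C → rt; CuI (10 mol%), 25, −40 → −20 °C; then Ac2O, DMAP (cat.), −20 °C → rt
Reagents that add atoms: acetic anhydride, CC(=O)OC(C)=O
Why: Iodine–magnesium exchange proceeds with retention of alkene geometry, copper-catalysed SN2 opening of the glycidate at its unsubstituted carbon leaves the S stereocentre untouched, and the magnesium alkoxide is acetylated in the same flask.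

Step 13
Reactants: 28 methyl (2S,4Z)-2-(acetyloxy)-5-({[tert-butyl(dimethyl)silyl]oxy}methyl)octa-4,7-dienoate
Product: 29 (5S)-5-[(2Z)-3-({[tert-butyl(dimethyl)silyl]oxy}methyl)hexa-2,5-dien-1-yl]-4-hydroxyfuran-2(5H)-one
Conditions: LiN(SiMe3)2 (2.3 equiv), THF, −78 → −30 °C; cold 0.5 M HCl
Reagents that add atoms: none
Why: Dieckmann-type intramolecular Claisen condensation (5-exo-trig attack of the acetate enolate on the methyl ester) should close the tetronic acid, kinetic deprotonation of the unhindered acetyl methyl at low temperature keeping the adjacent stereocentre intact.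

Step 14
Reactants: 29 (5S)-5-[(2Z)-3-({[tert-butyl(dimethyl)silyl]oxy}methyl)hexa-2,5-dien-1-yl]-4-hydroxyfuran-2(5H)-one
Product: 30 (2S)-2-[(2Z)-3-({[tert-butyl(dimethyl)silyl]oxy}methyl)hexa-2,5-dien-1-yl]-5-oxo-2,5-dihydrofuran-3-yl trifluoromethanesulfonate
Conditions: Tf2O, iPr2NEt, CH2Cl2, −78 °C
Reagents that add atoms: trifluoromethanesulfonic anhydride, O=S(=O)(OS(=O)(=O)C(F)(F)F)C(F)(F)F
Why: O-sulfonylation of the vinylogous acid with triflic anhydride gives the enol triflate as the handle for cross-coupling.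

Step 15
Reactants: 30 (2S)-2-[(2Z)-3-({[tert-butyl(dimethyl)silyl]oxy}methyl)hexa-2,5-dien-1-yl]-5-oxo-2,5-dihydrofuran-3-yl trifluoromethanesulfonate
Product: 31 (5S)-5-[(2Z)-3-({[tert-butyl(dimethyl)silyl]oxy}methyl)hexa-2,5-dien-1-yl]-4-(hydroxymethyl)furan-2(5H)-one
Conditions: Bu3SnCH2OH, Pd(PPh3)4 (5 mol%), LiCl, 1,4-dioxane, 90 °C
Reagents that add atoms: (tributylstannyl)methanol, CCCC[Sn](CCCC)(CCCC)CO
Why: Stille coupling of the electron-poor enol triflate with the hydroxymethylstannane transfers CH2OH to C4 of the butenolide under neutral conditions that should not epimerise C5.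

Step 16
Reactants: 19 (3S)-3-methyl-5-(2,6,6-trimethylcyclohex-1-en-1-yl)pent-1-en-3-ol; 31 (5S)-5-[(2Z)-3-({[tert-butyl(dimethyl)silyl]oxy}methyl)hexa-2,5-dien-1-yl]-4-(hydroxymethyl)furan-2(5H)-one
Product: 32 (5S)-5-[(2Z,5E,7S)-3-({[tert-butyl(dimethyl)silyl]oxy}methyl)-7-hydroxy-7-methyl-9-(2,6,6-trimethylcyclohex-1-en-1-yl)nona-2,5-dien-1-yl]-4-(hydroxymethyl)furan-2(5H)-one
Conditions: 19 (2 equiv), second-generation Hoveyda–Grubbs catalyst RuCl2(=CH-C6H4-2-OiPr)(H2IMes) (7 mol%), 1,4-benzoquinone (15 mol%), CH2Cl2, 40 °C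
Reagents that add atoms: none
Why: Olefin cross-metathesis joins the two terminal alkenes; the alkene next to the quaternary carbinol homodimerises slowly and enforces the E geometry, whereas the tetrasubstituted, trisubstituted and lactone alkenes are spectators, and benzoquinone suppresses migration of the skipped diene.

Step 17
Reactants: 32 (5S)-5-[(2Z,5E,7S)-3-({[tert-butyl(dimethyl)silyl]oxy}methyl)-7-hydroxy-7-methyl-9-(2,6,6-trimethylcyclohex-1-en-1-yl)nona-2,5-dien-1-yl]-4-(hydroxymethyl)furan-2(5H)-one
Product: 33 (5S)-4-(hydroxymethyl)-5-[(2Z,5E,7S)-7-hydroxy-3-(hydroxymethyl)-7-methyl-9-(2,6,6-trimethylcyclohex-1-en-1-yl)nona-2,5-dien-1-yl]furan-2(5H)-one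
Conditions: HF·pyridine, pyridine, THF, 0 °C → rt
Reagents that add atoms: none
Why: Buffered fluoride cleavage of the primary silyl ether (desilylation) is mild enough to leave the tertiary allylic alcohol, the skipped diene and the butenolide stereocentre unchanged.

**Compound list**

1 | diethyl 2-(propan-2-ylidene)propanedioate | CCOC(=O)C(=C(C)C)C(=O)OCC | starting material
2 | N,N-dimethylformamide dimethyl acetal | COC(OC)N(C)C | starting material
3 | diethyl 2-[(3E)-4-(dimethylamino)but-3-en-2-ylidene]propanedioate | CCOC(=O)C(C(=O)OCC)=C(C)/C=C/N(C)C | intermediate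
4 | ethyl 4-methyl-2-oxo-2H-pyran-3-carboxylate | CCOC(=O)C1=C(C)C=COC1=O | intermediate
5 | 2-methylprop-1-ene | CC(C)=C | starting material
6 | ethyl 5,8,8-trimethyl-3-oxo-2-oxabicyclo[2.2.2]oct-5-ene-4-carboxylate (racemic) | CCOC(=O)C12C(=O)OC(CC1(C)C)C=C2C | intermediate
7 | ethyl 2,6,6-trimethylcyclohexa-1,3-diene-1-carboxylate | CCOC(=O)C1=C(C)C=CCC1(C)C | intermediate
8 | ethyl 2,6,6-trimethylcyclohex-1-ene-1-carboxylate | CCOC(=O)C1=C(C)CCCC1(C)C | intermediate
9 | (2,6,6-trimethylcyclohex-1-en-1-yl)methanol | OCC1=C(C)CCCC1(C)C | intermediate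
10 | 2-(bromomethyl)-1,3,3-trimethylcyclohex-1-ene | BrCC1=C(C)CCCC1(C)C | intermediate
11 | 1-(trimethylsilyl)propyne | CC#C[Si](C)(C)C | starting material
12 | [3-(trimethylsilyl)prop-2-yn-1-yl]lithium | [Li]CC#C[Si](C)(C)C | intermediate
13 | trimethyl[4-(2,6,6-trimethylcyclohex-1-en-1-yl)but-1-yn-1-yl]silane | C[Si](C)(C)C#CCCC1=C(C)CCCC1(C)C | intermediate
14 | 2-(but-3-yn-1-yl)-1,3,3-trimethylcyclohex-1-ene | C#CCCC1=C(C)CCCC1(C)C | intermediate
15 | dimethyl[(1E)-2-methyl-4-(2,6,6-trimethylcyclohex-1-en-1-yl)but-1-en-1-yl]alumane | C[Al](C)/C=C(\C)CCC1=C(C)CCCC1(C)C | intermediate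
16 | (2E)-3-methyl-5-(2,6,6-trimethylcyclohex-1-en-1-yl)pent-2-en-1-ol | OC/C=C(\C)CCC1=C(C)CCCC1(C)C | intermediate
17 | [(2S,3S)-3-methyl-3-[2-(2,6,6-trimethylcyclohex-1-en-1-yl)ethyl]oxiran-2-yl]methanol | OC[C@@H]1O[C@@]1(C)CCC2=C(C)CCCC2(C)C | intermediate
18 | (2R,3S)-2-(iodomethyl)-3-methyl-3-[2-(2,6,6-trimethylcyclohex-1-en-1-yl)ethyl]oxirane | IC[C@@H]1O[C@@]1(C)CCC2=C(C)CCCC2(C)C | intermediate
19 | (3S)-3-methyl-5-(2,6,6-trimethylcyclohex-1-en-1-yl)pent-1-en-3-ol | C=C[C@@](C)(O)CCC1=C(C)CCCC1(C)C | intermediate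
20 | prop-2-yn-1-ol | OCC#C | starting material
21 | allylmagnesium bromide | C=CC[Mg]Br | starting material
22 | bromomagnesium (2Z)-3-(bromomagnesio)-2-(prop-2-en-1-yl)prop-2-en-1-olate (magnesium cis to CH2O) | Br[Mg]OC/C(CC=C)=C\[Mg]Br | intermediate
23 | (2Z)-3-iodo-2-(prop-2-en-1-yl)prop-2-en-1-ol | OC/C(CC=C)=C\I | intermediate
24 | tert-butyl{[(2Z)-3-iodo-2-(prop-2-en-1-yl)prop-2-en-1-yl]oxy}dimethylsilane | CC(C)(C)[Si](C)(C)OC/C(CC=C)=C\I | intermediate
25 | methyl (2S)-oxirane-2-carboxylate | COC(=O)[C@@H]1CO1 | starting material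
26 | chloro[(1Z)-2-({[tert-butyl(dimethyl)silyl]oxy}methyl)penta-1,4-dien-1-yl]magnesium | Cl[Mg]/C=C(\CO[Si](C)(C)C(C)(C)C)CC=C | intermediate
27 | methyl (2S,4Z)-5-({[tert-butyl(dimethyl)silyl]oxy}methyl)-2-[(chloromagnesio)oxy]octa-4,7-dienoate | COC(=O)[C@@H](O[Mg]Cl)C/C=C(\CO[Si](C)(C)C(C)(C)C)CC=C | intermediate
28 | methyl (2S,4Z)-2-(acetyloxy)-5-({[tert-butyl(dimethyl)silyl]oxy}methyl)octa-4,7-dienoate | COC(=O)[C@@H](OC(C)=O)C/C=C(\CO[Si](C)(C)C(C)(C)C)CC=C | intermediate
29 | (5S)-5-[(2Z)-3-({[tert-butyl(dimethyl)silyl]oxy}methyl)hexa-2,5-dien-1-yl]-4-hydroxyfuran-2(5H)-one | OC1=CC(=O)O[C@H]1C/C=C(\CO[Si](C)(C)C(C)(C)C)CC=C | intermediate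
30 | (2S)-2-[(2Z)-3-({[tert-butyl(dimethyl)silyl]oxy}methyl)hexa-2,5-dien-1-yl]-5-oxo-2,5-dihydrofuran-3-yl trifluoromethanesulfonate | FC(F)(F)S(=O)(=O)OC1=CC(=O)O[C@H]1C/C=C(\CO[Si](C)(C)C(C)(C)C)CC=C | intermediate
31 | (5S)-5-[(2Z)-3-({[tert-butyl(dimethyl)silyl]oxy}methyl)hexa-2,5-dien-1-yl]-4-(hydroxymethyl)furan-2(5H)-one | OCC1=CC(=O)O[C@H]1C/C=C(\CO[Si](C)(C)C(C)(C)C)CC=C | intermediate
32 | (5S)-5-[(2Z,5E,7S)-3-({[tert-butyl(dimethyl)silyl]oxy}methyl)-7-hydroxy-7-methyl-9-(2,6,6-trimethylcyclohex-1-en-1-yl)nona-2,5-dien-1-yl]-4-(hydroxymethyl)furan-2(5H)-one | CC1=C(CC[C@](C)(O)/C=C/C/C(=C/C[C@@H]2OC(=O)C=C2CO)CO[Si](C)(C)C(C)(C)C)C(C)(C)CCC1 | intermediate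
33 | (5S)-4-(hydroxymethyl)-5-[(2Z,5E,7S)-7-hydroxy-3-(hydroxymethyl)-7-methyl-9-(2,6,6-trimethylcyclohex-1-en-1-yl)nona-2,5-dien-1-yl]furan-2(5H)-one | CC1=C(CC[C@](C)(O)/C=C/C/C(=C/C[C@@H]2OC(=O)C=C2CO)CO)C(C)(C)CCC1 | target

**Step count and risks**

Total step count: 17. Longest linear sequence: 11 steps (steps 1–9, 16, 17); the butenolide branch (steps 10–15) has 6 steps before the union.

The three steps most likely to fail:

Step 2. The cycloaddition of a trisubstituted pyranone with an unactivated gaseous alkene may be too slow, so that thermal decomposition of 4, proton loss from the polarised transition state (ene-type addition) or a 1,5-hydrogen shift in the diene outruns clean product formation. The fallback sets out from 1 and comes back at 7. A Lewis-acid-promoted (EtAlCl2, CH2Cl2) normal-demand Diels–Alder reaction of 1 with (E)-penta-1,3-diene would give diethyl 2,6,6-trimethylcyclohex-3-ene-1,1-dicarboxylate F1, with the diene methyl next to the malonate carbon as in the related enone cycloadditions. Krapcho dealkoxycarbonylation (LiCl, wet DMSO, 160 °C) would give ethyl 2,6,6-trimethylcyclohex-3-ene-1-carboxylate F2. α-Selenenylation (LiN(iPr)2, then PhSeCl) would give ethyl 2,6,6-trimethyl-1-(phenylselanyl)cyclohex-3-ene-1-carboxylate F3, and oxidation with H2O2 would trigger syn-elimination, possible only towards the methyl-bearing ring carbon, to dienoate 7. This classical sequence builds the ring through a different pair of bonds and costs three steps.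

Step 16. The metathesis may suffer from statistical partner distribution (homodimerisation of the butenolide diene), sluggish turnover at the hindered carbinol alkene, or ruthenium-hydride migration of the skipped diene into conjugation. The fallback sets out from 19 and 28 and comes back at 32: the union is moved forward to the robust acetoxy ester, which has no lactone or free hydroxymethyl group and can be used in excess, and the butenolide is assembled afterwards. Cross-metathesis of 19 with 28 would give methyl (2S,4Z,7E,9S)-2-(acetyloxy)-5-({[tert-butyl(dimethyl)silyl]oxy}methyl)-9-hydroxy-9-methyl-11-(2,6,6-trimethylcyclohex-1-en-1-yl)undeca-4,7-dienoate F4. Dieckmann cyclisation with one extra equivalent of LiN(SiMe3)2 for the tertiary alkoxide would give (5S)-5-[(2Z,5E,7S)-3-({[tert-butyl(dimethyl)silyl]oxy}methyl)-7-hydroxy-7-methyl-9-(2,6,6-trimethylcyclohex-1-en-1-yl)nona-2,5-dien-1-yl]-4-hydroxyfuran-2(5H)-one F5. Selective O-triflation of the acidic enol at −78 °C would give (2S)-2-[(2Z,5E,7S)-3-({[tert-butyl(dimethyl)silyl]oxy}methyl)-7-hydroxy-7-methyl-9-(2,6,6-trimethylcyclohex-1-en-1-yl)nona-2,5-dien-1-yl]-5-oxo-2,5-dihydrofuran-3-yl trifluoromethanesulfonate F6. The hydroxymethyl Stille coupling of step 15 applied to F6 would then give 32.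

Step 13. The base may enolise the acetoxy ester at its oxygen-bearing stereogenic α-carbon instead of at the acetyl methyl, which would erode the enantiomeric purity of the future lactone carbon or cause β-elimination. The fallback sets out from 27 and comes back at 29. Quenching 27 with aqueous NH4Cl instead of acetic anhydride would give methyl (2S,4Z)-5-({[tert-butyl(dimethyl)silyl]oxy}methyl)-2-hydroxyocta-4,7-dienoate F7. Crossed Claisen condensation with the lithium enolate of ethyl acetate (3.5 equiv, THF, −78 °C) would give ethyl (4S,6Z)-7-({[tert-butyl(dimethyl)silyl]oxy}methyl)-4-hydroxy-3-oxodeca-6,9-dienoate F8; the α-alkoxide formed first shields the stereocentre from deprotonation. Mild base (K2CO3, MeOH) would lactonise F8 to tetronic acid 29.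

Further compounds
F1 | step 2 | diethyl 2,6,6-trimethylcyclohex-3-ene-1,1-dicarboxylate (racemic) | CCOC(=O)C1(C(=O)OCC)C(C)C=CCC1(C)C
F2 | step 2 | ethyl 2,6,6-trimethylcyclohex-3-ene-1-carboxylate (racemic, diastereomer mixture) | CCOC(=O)C1C(C)C=CCC1(C)C
F3 | step 2 | ethyl 2,6,6-trimethyl-1-(phenylselanyl)cyclohex-3-ene-1-carboxylate (racemic) | CCOC(=O)C1([Se]c2ccccc2)C(C)C=CCC1(C)C
F4 | step 16 | methyl (2S,4Z,7E,9S)-2-(acetyloxy)-5-({[tert-butyl(dimethyl)silyl]oxy}methyl)-9-hydroxy-9-methyl-11-(2,6,6-trimethylcyclohex-1-en-1-yl)undeca-4,7-dienoate | COC(=O)[C@@H](OC(C)=O)C/C=C(\CO[Si](C)(C)C(C)(C)C)C/C=C/[C@@](C)(O)CCC1=C(C)CCCC1(C)C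
F5 | step 16 | (5S)-5-[(2Z,5E,7S)-3-({[tert-butyl(dimethyl)silyl]oxy}methyl)-7-hydroxy-7-methyl-9-(2,6,6-trimethylcyclohex-1-en-1-yl)nona-2,5-dien-1-yl]-4-hydroxyfuran-2(5H)-one | OC1=CC(=O)O[C@H]1C/C=C(\CO[Si](C)(C)C(C)(C)C)C/C=C/[C@@](C)(O)CCC2=C(C)CCCC2(C)C
F6 | step 16 | (2S)-2-[(2Z,5E,7S)-3-({[tert-butyl(dimethyl)silyl]oxy}methyl)-7-hydroxy-7-methyl-9-(2,6,6-trimethylcyclohex-1-en-1-yl)nona-2,5-dien-1-yl]-5-oxo-2,5-dihydrofuran-3-yl trifluoromethanesulfonate | FC(F)(F)S(=O)(=O)OC1=CC(=O)O[C@H]1C/C=C(\CO[Si](C)(C)C(C)(C)C)C/C=C/[C@@](C)(O)CCC2=C(C)CCCC2(C)C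
F7 | step 13 | methyl (2S,4Z)-5-({[tert-butyl(dimethyl)silyl]oxy}methyl)-2-hydroxyocta-4,7-dienoate | COC(=O)[C@@H](O)C/C=C(\CO[Si](C)(C)C(C)(C)C)CC=C
F8 | step 13 | ethyl (4S,6Z)-7-({[tert-butyl(dimethyl)silyl]oxy}methyl)-4-hydroxy-3-oxodeca-6,9-dienoate | CCOC(=O)CC(=O)[C@@H](O)C/C=C(\CO[Si](C)(C)C(C)(C)C)CC=C
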